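**Retrosynthetic overview**

1. Target ⇐ acyclic hexamethyl ether alcohol: BBr3 closes the dihydrofuran ring through C2–O and removes the methyl ethers. This is the only ring made in the route and it is formed in the last step; all four benzene rings are bought.
2. Alcohol ⇐ racemic 1,2,2-triarylethanone by dynamic kinetic hydrogenation, which sets C3.
3. Triarylethanone ⇐ 1,2-aryl shift (semipinacol) of the chlorohydrin made from the ring A arylmagnesium bromide and an α-chloro deoxybenzoin; this forms the C3–C3a bond (ring A = benzo ring of the benzofuran).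
4. Both partners ⇐ one deoxybenzoin: deoxygenation gives the bibenzyl (ring A with its side chain), α-chlorination gives the electrophile.
5. Deoxybenzoin ⇐ anisole + bromoacetyl bromide (Friedel–Crafts) and resorcinol (O-methylation, C–H borylation), joined by Suzuki coupling.

Assumption: racemic intermediates are drawn as one enantiomer, and the sense of induction of RuCl2[(R)-xylbinap][(R)-daipen] is taken from simple aryl alkyl ketones (the mirror-image complex is used if it proves opposite).

**Route**

Step 1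
Reactants: 1 resorcinol (benzene-1,3-diol)
Product: 2 1,3-dimethoxybenzene
Conditions: MeI, K2CO3, acetone, reflux
Reagents that add atoms: iodomethane, CI
Why: Williamson ether synthesis; both phenoxides are O-methylated by SN2 on iodomethane, giving the methyl ethers that later direct the lithiation.

Step 2
Reactants: 2 1,3-dimethoxybenzene
Product: 3 2-(3,5-dimethoxyphenyl)-4,4,5,5-tetramethyl-1,3,2-dioxaborolane
Conditions: [Ir(OMe)(cod)]2 (1 mol %), dtbpy (2 mol %), B2pin2 (0.55 equiv), hexane, 80 °C
Reagents that add atoms: bis(pinacolato)diboron, CC1(C)OB(OC1(C)C)B1OC(C)(C)C(C)(C)O1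
Why: Sterically controlled aromatic C–H borylation; only the C5–H, meta to both methoxy groups, has no ortho substituent, so it alone is borylated.

Step 3
Reactants: 4 anisole (methoxybenzene); 5 bromoacetyl bromide
Product: 6 2-bromo-1-(4-methoxyphenyl)ethan-1-one
Conditions: AlCl3 (1.1 equiv), CH2Cl2, −10 → 0 °C
Reagents that add atoms: none
Why: Friedel–Crafts acylation of anisole is para-selective and stops after one acylation because the ketone–AlCl3 complex is deactivated.

Step 4
Reactants: 3 2-(3,5-dimethoxyphenyl)-4,4,5,5-tetramethyl-1,3,2-dioxaborolane; 6 2-bromo-1-(4-methoxyphenyl)ethan-1-one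
Product: 7 2-(3,5-dimethoxyphenyl)-1-(4-methoxyphenyl)ethan-1-one
Conditions: Pd(OAc)2 (3 mol %), P(o-tol)3 (9 mol %), K3PO4, THF/H2O, 25 → 40 °C
Reagents that add atoms: none
Why: Suzuki–Miyaura coupling at an sp3 carbon; oxidative addition into the activated C–Br bond of the α-bromo ketone, transmetalation from the boronate and reductive elimination give the deoxybenzoin, a known reaction class for α-bromo carbonyl compounds.

Step 5
Reactants: 7 2-(3,5-dimethoxyphenyl)-1-(4-methoxyphenyl)ethan-1-one
Product: 8 1,3-dimethoxy-5-[2-(4-methoxyphenyl)ethyl]benzene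
Conditions: Et3SiH (3 equiv), CF3CO2H, 0 °C → rt
Reagents that add atoms: none
Why: Ionic hydrogenation; the protonated para-methoxyaryl ketone and then the derived benzylic cation each take hydride from Et3SiH, reducing C=O to CH2.

Step 6
Reactants: 7 2-(3,5-dimethoxyphenyl)-1-(4-methoxyphenyl)ethan-1-one
Product: 10 rac-2-chloro-2-(3,5-dimethoxyphenyl)-1-(4-methoxyphenyl)ethan-1-one, via lithium enolate 9 (not isolated)
Conditions: LiN(SiMe3)2, THF, −78 °C; then TsCl, −78 → 0 °C
Reagents that add atoms: 4-methylbenzenesulfonyl chloride, Cc1ccc(cc1)S(Cl)(=O)=O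
Why: Enolate α-chlorination; the preformed lithium enolate attacks the chlorine of TsCl, which avoids the ring halogenation that electrophilic chlorinating agents would cause on the dimethoxyarene, and the new stereocentre is racemic.

Step 7
Reactants: 8 1,3-dimethoxy-5-[2-(4-methoxyphenyl)ethyl]benzene; 10 rac-2-chloro-2-(3,5-dimethoxyphenyl)-1-(4-methoxyphenyl)ethan-1-one
Product: 14 rac-2-(3,5-dimethoxyphenyl)-2-{2,6-dimethoxy-4-[2-(4-methoxyphenyl)ethyl]phenyl}-1-(4-methoxyphenyl)ethan-1-one, via aryllithium 11 (not isolated), via arylmagnesium bromide 12 (not isolated), via bromomagnesium alkoxide 13 (not isolated)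
Conditions: n-BuLi, THF, 0 °C → rt; MgBr2·OEt2, 0 °C; 10, PhMe, −40 → 0 °C; then 80 °C
Reagents that add atoms: none
Why: Directed ortho-metalation between the two methoxy groups, Cornforth–Felkin 1,2-addition of the arylmagnesium bromide anti to the C–Cl bond, then a semipinacol rearrangement of the magnesium chlorohydrinate in which the electron-rich ring A aryl, anti-periplanar to C–Cl, makes a concerted 1,2-shift with loss of chloride (the 3,5-dimethoxybenzylic carbon cannot ionise unassisted, and para-anisyl migration would force ring A to eclipse the dimethoxyphenyl group); this forms the C3–C3a bond and leaves a racemic, enolisable stereocentre.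

Step 8
Reactants: 14 rac-2-(3,5-dimethoxyphenyl)-2-{2,6-dimethoxy-4-[2-(4-methoxyphenyl)ethyl]phenyl}-1-(4-methoxyphenyl)ethan-1-one
Product: 15 (1S,2S)-2-(3,5-dimethoxyphenyl)-2-{2,6-dimethoxy-4-[2-(4-methoxyphenyl)ethyl]phenyl}-1-(4-methoxyphenyl)ethan-1-ol
Conditions: RuCl2[(R)-xylbinap][(R)-daipen] (1 mol %), KOtBu (0.3 equiv), H2 (20 bar), i-PrOH/THF, 30 °C
Reagents that add atoms: none
Why: Proposed new method: dynamic kinetic resolution by Noyori-type hydrogenation of a 1,2,2-triarylethanone; the doubly benzylic α-C–H (pKa about 18) is epimerised through the potassium enolate faster than the C=O is reduced, and the outer-sphere Ru–H/N–H transfer selects the ketone enantiomer that places the bulky 2,6-dimethoxyaryl group anti to the incoming hydride (Felkin–Anh) inside the aryl/alkyl-differentiating pocket, which sets C2 of the ethanol (the future C3, S) together with the carbinol centre (S); the closest known reaction type is the DKR hydrogenation of racemic α-aryl cycloalkanones and α-aryl-α-alkyl ketones with RuCl2(diphosphine)(diamine)/KOtBu, not yet shown for α,α-diaryl ketones.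

Step 9
Reactants: 15 (1S,2S)-2-(3,5-dimethoxyphenyl)-2-{2,6-dimethoxy-4-[2-(4-methoxyphenyl)ethyl]phenyl}-1-(4-methoxyphenyl)ethan-1-ol
Product: 17 5-[(2S,3S)-4-hydroxy-2-(4-hydroxyphenyl)-6-[2-(4-hydroxyphenyl)ethyl]-2,3-dihydro-1-benzofuran-3-yl]benzene-1,3-diol, via pentamethyl ether 16 (not isolated)
Conditions: BBr3 (10 equiv), CH2Cl2, −78 °C → rt; MeOH/H2O quench
Reagents that add atoms: none
Why: BBr3 ionises the para-methoxybenzylic alcohol and the neighbouring ortho-methoxy oxygen of ring A traps the cation in a 5-exo cyclisation anti to the C3 aryl group (the oxonium loses CH3Br), so C2 is re-set trans (S) under kinetic and thermodynamic control while C3 is untouched; the same reagent then cleaves the five remaining aryl methyl ethers (Lewis-acid ether cleavage).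

**Compound list**

1 | resorcinol (benzene-1,3-diol) | Oc1cccc(O)c1 | starting material
2 | 1,3-dimethoxybenzene | COc1cccc(OC)c1 | intermediate
3 | 2-(3,5-dimethoxyphenyl)-4,4,5,5-tetramethyl-1,3,2-dioxaborolane | COc1cc(OC)cc(c1)B1OC(C)(C)C(C)(C)O1 | intermediate
4 | anisole (methoxybenzene) | COc1ccccc1 | starting material
5 | bromoacetyl bromide | BrCC(Br)=O | starting material
6 | 2-bromo-1-(4-methoxyphenyl)ethan-1-one | COc1ccc(cc1)C(=O)CBr | intermediate
7 | 2-(3,5-dimethoxyphenyl)-1-(4-methoxyphenyl)ethan-1-one | COc1ccc(cc1)C(=O)Cc1cc(OC)cc(OC)c1 | intermediate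
8 | 1,3-dimethoxy-5-[2-(4-methoxyphenyl)ethyl]benzene | COc1ccc(CCc2cc(OC)cc(OC)c2)cc1 | intermediate
9 | lithium (Z)-enolate of 7 (not isolated) | [Li]O/C(=C\c1cc(OC)cc(OC)c1)c1ccc(OC)cc1 | intermediate
10 | rac-2-chloro-2-(3,5-dimethoxyphenyl)-1-(4-methoxyphenyl)ethan-1-one | COc1ccc(cc1)C(=O)C(Cl)c1cc(OC)cc(OC)c1 | intermediate
11 | {2,6-dimethoxy-4-[2-(4-methoxyphenyl)ethyl]phenyl}lithium (not isolated) | [Li]c1c(OC)cc(CCc2ccc(OC)cc2)cc1OC | intermediate
12 | {2,6-dimethoxy-4-[2-(4-methoxyphenyl)ethyl]phenyl}magnesium bromide (not isolated) | Br[Mg]c1c(OC)cc(CCc2ccc(OC)cc2)cc1OC | intermediate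
13 | bromomagnesium alkoxide of rac-(1R*,2S*)-2-chloro-2-(3,5-dimethoxyphenyl)-1-{2,6-dimethoxy-4-[2-(4-methoxyphenyl)ethyl]phenyl}-1-(4-methoxyphenyl)ethan-1-ol (not isolated; racemic, one enantiomer drawn) | Br[Mg]O[C@](c1ccc(OC)cc1)(c1c(OC)cc(CCc2ccc(OC)cc2)cc1OC)[C@@H](Cl)c1cc(OC)cc(OC)c1 | intermediate
14 | rac-2-(3,5-dimethoxyphenyl)-2-{2,6-dimethoxy-4-[2-(4-methoxyphenyl)ethyl]phenyl}-1-(4-methoxyphenyl)ethan-1-one | COc1ccc(cc1)C(=O)C(c1cc(OC)cc(OC)c1)c1c(OC)cc(CCc2ccc(OC)cc2)cc1OC | intermediate
15 | (1S,2S)-2-(3,5-dimethoxyphenyl)-2-{2,6-dimethoxy-4-[2-(4-methoxyphenyl)ethyl]phenyl}-1-(4-methoxyphenyl)ethan-1-ol | O[C@H](c1ccc(OC)cc1)[C@@H](c1cc(OC)cc(OC)c1)c1c(OC)cc(CCc2ccc(OC)cc2)cc1OC | intermediate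
16 | (2S,3S)-3-(3,5-dimethoxyphenyl)-4-methoxy-2-(4-methoxyphenyl)-6-[2-(4-methoxyphenyl)ethyl]-2,3-dihydro-1-benzofuran (not isolated) | COc1ccc(CCc2cc(OC)c3c(c2)O[C@H](c2ccc(OC)cc2)[C@H]3c2cc(OC)cc(OC)c2)cc1 | intermediate
17 | 5-[(2S,3S)-4-hydroxy-2-(4-hydroxyphenyl)-6-[2-(4-hydroxyphenyl)ethyl]-2,3-dihydro-1-benzofuran-3-yl]benzene-1,3-diol (trans) | Oc1ccc(CCc2cc(O)c3c(c2)O[C@H](c2ccc(O)cc2)[C@H]3c2cc(O)cc(O)c2)cc1 | target

**Step count and risks**

Total step count: 9. Longest linear sequence: 7 steps (1, 2, 4, 5, 7, 8, 9).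

The three steps most likely to fail:

Step 7 (semipinacol 1,2-aryl shift). The hindered arylmagnesium bromide 12 may enolise 10 instead of adding. The alkoxide 13 may close to the epoxide, or the para-anisyl group may migrate and give the isomeric ketone. The fallback uses no rearrangement and no enolisable electrophile; it sets out from 7 and 8 and comes back at 14. Ketone 7 is oxidised with SeO2 (dioxane/H2O, 100 °C) to 1-(3,5-dimethoxyphenyl)-2-(4-methoxyphenyl)ethane-1,2-dione F1. The aryllithium made from 8 (n-BuLi, THF) adds at −78 °C to the carbonyl next to the dimethoxyphenyl ring, the anisoyl carbonyl being the less electrophilic one. This gives the tertiary α-ketol rac-2-(3,5-dimethoxyphenyl)-2-{2,6-dimethoxy-4-[2-(4-methoxyphenyl)ethyl]phenyl}-2-hydroxy-1-(4-methoxyphenyl)ethan-1-one F2. SmI2 (THF/MeOH, −78 °C) then removes the α-hydroxyl to give 14.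

Step 8 (the proposed new step). The hindered ketone may be reduced slowly, or the catalyst may not distinguish the two α-aryl groups well enough, giving low ee at the future C3. The fallback uses known chemistry only; it sets out from 14 and comes back at 15. NaBH4 (THF/MeOH, 0 °C) reduces 14 under Felkin–Anh control to the racemic alcohol rac-(1RS,2RS)-2-(3,5-dimethoxyphenyl)-2-{2,6-dimethoxy-4-[2-(4-methoxyphenyl)ethyl]phenyl}-1-(4-methoxyphenyl)ethan-1-ol F3. Preparative chromatography on a chiral stationary phase gives 15. The unwanted enantiomer is oxidised back to 14 with Dess–Martin periodinane and recycled.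

Step 9 (BBr3 cascade). The C2 cation could lose the C3 proton or take a 1,2-hydride shift, which would erode the ee at C3, and excess BBr3 can re-open the C2–O bond and degrade the pentaphenol. The fallback separates ring closure from deprotection and changes the deprotection mechanism; it sets out from 15 and comes back at 17. Alcohol 15 is cyclised with HNTf2 (5 mol %) in hexafluoroisopropanol at 0 °C (methoxy participation, loss of methanol). Compound 16 is isolated and its ee and trans geometry are checked. Its five methyl ethers are then cleaved with BCl3/n-Bu4NI in CH2Cl2 at −78 → 0 °C, an iodide-driven SN2 demethylation that is less prone to ionise the C2–O bond, to give 17.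

**Further compounds**

F1 | step 7 | 1-(3,5-dimethoxyphenyl)-2-(4-methoxyphenyl)ethane-1,2-dione | COc1ccc(cc1)C(=O)C(=O)c1cc(OC)cc(OC)c1
F2 | step 7 | rac-2-(3,5-dimethoxyphenyl)-2-{2,6-dimethoxy-4-[2-(4-methoxyphenyl)ethyl]phenyl}-2-hydroxy-1-(4-methoxyphenyl)ethan-1-one | COc1ccc(cc1)C(=O)C(O)(c1cc(OC)cc(OC)c1)c1c(OC)cc(CCc2ccc(OC)cc2)cc1OC
F3 | step 8 | rac-(1RS,2RS)-2-(3,5-dimethoxyphenyl)-2-{2,6-dimethoxy-4-[2-(4-methoxyphenyl)ethyl]phenyl}-1-(4-methoxyphenyl)ethan-1-ol (racemate, one enantiomer drawn) | O[C@H](c1ccc(OC)cc1)[C@@H](c1cc(OC)cc(OC)c1)c1c(OC)cc(CCc2ccc(OC)cc2)cc1OC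
F0 | step 9 | none | none
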